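**Plan**
- Cuts: with the two phenols masked as benzyl ethers, the benzylic ether bonds C2–O3 and C6–O7 are cut first. This opens both oxolane rings to an acyclic 2,3-dibenzylbutane-1,2,3,4-tetrol. The carbon–carbon bonds C1–C2 and C5–C6 are cut next.
- Enabling feature: in the 3,7-dioxabicyclo[3.3.0]octane the ring-fusion atoms C1 and C5 are adjacent tertiary carbinols exchanged by a twofold axis. Each carries one OCH2 carbon (C8, C4) and one ArCH carbon (C2, C6). The chain C8–C1(O)–C5(O)–C4 is therefore tartaric acid with its carboxyl carbons reduced and its two α-hydrogens replaced by benzylic carbons.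
- Forward: the benzylic bromide is made in two steps. D-tartrate acetonide is then benzylated at both α-carbons through successive ester enolates (chain assembly, no ring). The esters become CH2OH, the ketal is removed, DDQ closes ring A (C2–O3) and then ring B (C6–O7) in one flask, and hydrogenolysis frees the phenols.
- Stereochemistry: C1 and C5 are the two stereocentres of D-tartaric acid, carried over by retentive alkylation. C2 and C6 arise under substrate control in the ring closures, with the aryl groups on the convex face, cis to the angular hydroxyls.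

Key step: step 3

Remark on the chemistry: the first benzylation is taken to proceed with net retention, as is established for monoalkylation of this dioxolane enolate. The absolute configuration of every later compound rests on that point.

Step 1
Reactants: 1 4-benzyloxy-3-methoxybenzaldehyde (O-benzylvanillin)
Product: 2 (4-benzyloxy-3-methoxyphenyl)methanol
Conditions: NaBH4, MeOH, 0 °C → rt
Reagents that add atoms: none
Why: Borohydride reduction of an aromatic aldehyde is fast and chemoselective, leaves both aryl ethers untouched and creates no stereocentre.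

Step 2
Reactants: 2 (4-benzyloxy-3-methoxyphenyl)methanol
Product: 3 4-benzyloxy-3-methoxybenzyl bromide
Conditions: PBr3 (0.4 equiv), Et2O, 0 °C
Reagents that add atoms: phosphorus tribromide, BrP(Br)Br
Why: Bromination of an electron-rich benzylic alcohol with PBr3 runs through the phosphite ester and bromide displacement at 0 °C without harming the ethers, and the self-alkylating bromide is used directly.

Step 3
Reactants: 4 dimethyl (4S,5S)-2,2-dimethyl-1,3-dioxolane-4,5-dicarboxylate (dimethyl 2,3-O-isopropylidene-D-tartrate); 3 4-benzyloxy-3-methoxybenzyl bromide (two equivalents in all)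
Product: 8 dimethyl (4S,5S)-4,5-bis[(4-benzyloxy-3-methoxyphenyl)methyl]-2,2-dimethyl-1,3-dioxolane-4,5-dicarboxylate, via first lithium enolate 5 (not isolated), via monobenzyl diester 6 (not isolated), via second lithium enolate 7 (not isolated)
Conditions: LiN(iPr)2 (1.05 equiv), THF–DMPU, −78 °C; 3 (1.0 equiv), −78 °C; then LiN(iPr)2 (1.1 equiv), −78 °C; 3 (1.3 equiv), −78 → −40 °C; aq. NH4Cl
Reagents that add atoms: none
Why: Lithium diisopropylamide removes one α-hydrogen of 4 to give the exocyclic ester enolate 5, which persists at −78 °C because the ring C–O bond at the β-carbon lies close to the nodal plane of the enolate π system and cannot be expelled, and SN2 attack on bromide 3 forms C1–C2 (target numbering); a second equivalent of base enolises the only α-hydrogen left in 6 and the same event forms C5–C6. The closest known reaction type is the stereoretentive alkylation of tartrate acetonide lithium enolates with allylic and benzylic halides, from which trans-dialkylated diesters are also known. No ring is closed in this step. The first quaternary centre is controlled by the neighbouring ring stereocentre: A(1,3) strain with the exocyclic enolate pushes the adjacent ester pseudoaxial and tips an acetal methyl over the opposite face, so the bromide enters cis to that ester, where the proton had been (retention, 4S). The second centre is controlled by the new quaternary carbon, since the bromide approaches anti to its benzyl arm and again cis to its ester, which should give the trans, twofold-symmetric (4S,5S) diester, with the meso isomer removable by chromatography. The step needs C- over O-alkylation, trans over cis dibenzylation and no loss of enantiopurity; the soft benzylic bromide secures the first, the two matched facial biases the second, and charging base one equivalent at a time keeps the achiral dienolate of 4 from forming.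

Step 4
Reactants: 8 dimethyl (4S,5S)-4,5-bis[(4-benzyloxy-3-methoxyphenyl)methyl]-2,2-dimethyl-1,3-dioxolane-4,5-dicarboxylate
Product: 9 [(4R,5R)-4,5-bis[(4-benzyloxy-3-methoxyphenyl)methyl]-2,2-dimethyl-1,3-dioxolane-4,5-diyl]dimethanol
Conditions: LiAlH4, THF, 0 °C → reflux; H2O quench
Reagents that add atoms: none
Why: LiAlH4 ester reduction copes with hindered α-alkoxy esters, spares the ketal and the aryl benzyl ethers, and cannot disturb the two quaternary centres, whose descriptors change to R,R only through the priority rules.

Step 5
Reactants: 9 [(4R,5R)-4,5-bis[(4-benzyloxy-3-methoxyphenyl)methyl]-2,2-dimethyl-1,3-dioxolane-4,5-diyl]dimethanol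
Product: 10 (2R,3R)-2,3-bis[(4-benzyloxy-3-methoxyphenyl)methyl]butane-1,2,3,4-tetrol
Conditions: 2 M aq. HCl, THF, 50 °C (acetone removed by evaporation)
Reagents that add atoms: none
Why: Acid-catalysed ketal hydrolysis is done here because no acid-labile benzylic C–O bond exists yet, the tertiary carbinols are flanked by β-oxygens and do not ionise, and aryl benzyl ethers tolerate dilute HCl.

Step 6
Reactants: 10 (2R,3R)-2,3-bis[(4-benzyloxy-3-methoxyphenyl)methyl]butane-1,2,3,4-tetrol
Product: 12 (1S,2R,5S,6R)-2,6-bis(4-benzyloxy-3-methoxyphenyl)-3,7-dioxabicyclo[3.3.0]octane-1,5-diol (di-O-benzylprinsepiol), via monocyclised oxolane triol 11 (not isolated)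
Conditions: DDQ (2.2 equiv), 4 Å MS, CH2Cl2, 0 °C → rt
Reagents that add atoms: none
Why: In this DDQ-mediated benzylic C–H oxidation with internal alcohol capture (oxidative etherification of a p-alkoxybenzyl position), hydride loss from each ArCH2 para to the benzyloxy group gives a quinone-methide-like cation that only the primary OH on the other carbinol carbon can reach through a five-membered 5-exo-trig closure, and the aryl group takes the less crowded position trans to the CH2O arm of the adjacent carbon, which is the convex face and cis to the angular OH, so that C2 and C6 should both be set as R.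

Step 7
Reactants: 12 (1S,2R,5S,6R)-2,6-bis(4-benzyloxy-3-methoxyphenyl)-3,7-dioxabicyclo[3.3.0]octane-1,5-diol
Product: 13 prinsepiol, (1S,2R,5S,6R)-2,6-bis(4-hydroxy-3-methoxyphenyl)-3,7-dioxabicyclo[3.3.0]octane-1,5-diol
Conditions: H2 (1 atm), 10% Pd/C, EtOAc, rt, stopped after two equivalents of H2
Reagents that add atoms: none
Why: In catalytic hydrogenolysis the unhindered PhCH2–OAr bonds are cleaved much faster than the secondary C2–O3 and C6–O7 bonds, which sit next to quaternary carbons, especially in a neutral aprotic solvent, and no stereocentre is touched.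

**Compound list**
1 | 4-benzyloxy-3-methoxybenzaldehyde (O-benzylvanillin) | COc1cc(C=O)ccc1OCc1ccccc1 | starting material
2 | (4-benzyloxy-3-methoxyphenyl)methanol | COc1cc(CO)ccc1OCc1ccccc1 | intermediate
3 | 4-benzyloxy-3-methoxybenzyl bromide | COc1cc(CBr)ccc1OCc1ccccc1 | intermediate
4 | dimethyl (4S,5S)-2,2-dimethyl-1,3-dioxolane-4,5-dicarboxylate | COC(=O)[C@H]1OC(C)(C)O[C@@H]1C(=O)OC | starting material
5 | lithium ester enolate of 4 (one α-carbon enolised, the 5S centre intact, enolate geometry undefined) | COC(=O)[C@H]1OC(C)(C)OC1=C(OC)[O-].[Li+] | intermediate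
6 | dimethyl (4S,5S)-4-[(4-benzyloxy-3-methoxyphenyl)methyl]-2,2-dimethyl-1,3-dioxolane-4,5-dicarboxylate | COC(=O)[C@@]1(Cc2ccc(OCc3ccccc3)c(OC)c2)OC(C)(C)O[C@@H]1C(=O)OC | intermediate
7 | lithium ester enolate of 6 (C5 enolised, the quaternary 4S centre intact, enolate geometry undefined) | COC(=O)[C@@]1(Cc2ccc(OCc3ccccc3)c(OC)c2)OC(C)(C)OC1=C(OC)[O-].[Li+] | intermediate
8 | dimethyl (4S,5S)-4,5-bis[(4-benzyloxy-3-methoxyphenyl)methyl]-2,2-dimethyl-1,3-dioxolane-4,5-dicarboxylate | COC(=O)[C@@]1(Cc2ccc(OCc3ccccc3)c(OC)c2)OC(C)(C)O[C@]1(Cc1ccc(OCc2ccccc2)c(OC)c1)C(=O)OC | intermediate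
9 | [(4R,5R)-4,5-bis[(4-benzyloxy-3-methoxyphenyl)methyl]-2,2-dimethyl-1,3-dioxolane-4,5-diyl]dimethanol | OC[C@@]1(Cc2ccc(OCc3ccccc3)c(OC)c2)OC(C)(C)O[C@]1(Cc1ccc(OCc2ccccc2)c(OC)c1)CO | intermediate
10 | (2R,3R)-2,3-bis[(4-benzyloxy-3-methoxyphenyl)methyl]butane-1,2,3,4-tetrol | OC[C@](O)(Cc1ccc(OCc2ccccc2)c(OC)c1)[C@@](O)(Cc1ccc(OCc2ccccc2)c(OC)c1)CO | intermediate
11 | (2R,3S,4R)-2-(4-benzyloxy-3-methoxyphenyl)-4-[(4-benzyloxy-3-methoxyphenyl)methyl]-3-(hydroxymethyl)oxolane-3,4-diol | COc1cc([C@H]2OC[C@](O)(Cc3ccc(OCc4ccccc4)c(OC)c3)[C@]2(O)CO)ccc1OCc1ccccc1 | intermediate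
12 | (1S,2R,5S,6R)-2,6-bis(4-benzyloxy-3-methoxyphenyl)-3,7-dioxabicyclo[3.3.0]octane-1,5-diol | COc1cc([C@H]2OC[C@]3(O)[C@@H](c4ccc(OCc5ccccc5)c(OC)c4)OC[C@]23O)ccc1OCc1ccccc1 | intermediate
13 | prinsepiol | COc1cc([C@H]2OC[C@]3(O)[C@@H](c4ccc(O)c(OC)c4)OC[C@]23O)ccc1O | target

**Step count and risks**
Total steps: 7. Longest linear sequence: 7 (1 → 13). The tartrate branch enters at step 3.

Step 3. The second enolate sits beside a fully substituted carbon. C-benzylation may therefore be slow and lose out to β-elimination or Claisen-type self-condensation on warming, and facial selectivity may drift towards the meso series. The fallback sets out from 6, isolated after the first stage. Treatment of 6 with LiN(iPr)2 and Me3SiCl at −78 °C gives the thermally stable trimethylsilyl ketene acetal F1. This is benzylated with bromide 3 under catalytic ZnBr2 in CH2Cl2. This is a Lewis-acid SN1 alkylation in which the small, very reactive p-alkoxybenzyl cation attacks anti to the resident benzyl arm. The route is rejoined at 8.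

Step 6. The newly formed benzylic ether C–H may be oxidised further. The cation may also be captured by the second arene (aryltetralin formation), or the free tertiary hydroxyls may drive C1–C5 fragmentation or a semipinacol shift. The fallback sets out from 9 and runs the DDQ closure before the ketal is removed. In 9 the dioxolane masks both tertiary oxygens and holds each CH2OH cis to the benzyl arm it must capture. This should give the propellane-type 1,5-O-isopropylidene derivative F2. Dilute aqueous acid (1 M HCl, THF, rt to 40 °C) then releases the diol, and the route is rejoined at 12.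

Step 7. Hydrogenolysis may run on into the C2–O3 and C6–O7 bonds and open the bicycle. The fallback sets out from 10, where no such bond exists. H2 over 10% Pd/C in MeOH gives the hexol F3. Ag2O in dry acetone then oxidises both guaiacyl units to p-quinone methides, and the primary hydroxyls capture these by 1,6-addition. This delivers 13 directly, so no reduction follows ring closure.

**Further compounds**
F1 | step 3 | methyl (4S)-4-[(4-benzyloxy-3-methoxyphenyl)methyl]-5-[methoxy(trimethylsilyloxy)methylidene]-2,2-dimethyl-1,3-dioxolane-4-carboxylate | COC(=O)[C@@]1(Cc2ccc(OCc3ccccc3)c(OC)c2)OC(C)(C)OC1=C(OC)O[Si](C)(C)C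
F2 | step 6 | (1S,2R,5S,6R)-2,6-bis(4-benzyloxy-3-methoxyphenyl)-1,5-(isopropylidenedioxy)-3,7-dioxabicyclo[3.3.0]octane | COc1cc([C@H]2OC[C@]3(OC(C)(C)O4)[C@@H](c5ccc(OCc6ccccc6)c(OC)c5)OC[C@]234)ccc1OCc1ccccc1
F3 | step 7 | (2R,3R)-2,3-bis[(4-hydroxy-3-methoxyphenyl)methyl]butane-1,2,3,4-tetrol | OC[C@](O)(Cc1ccc(O)c(OC)c1)[C@@](O)(Cc1ccc(O)c(OC)c1)CO
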